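**Retrosynthetic overview**

- The target comes from a 3-(phenylsulfonyl)chroman-5,8-dione by base-induced loss of benzenesulfinate across C3–C4; that quinone comes from the 8-amino and, before it, the 8-nitro-5,6-dimethoxy-3-(phenylsulfonyl)chroman.
- The pyran ring is cut at C3–C4 and at O1–C8a: an anionic [3+3] annulation joins the O,C-dianion of a β-hydroxy sulfone (the O1–C2–C3 unit, with the C2 stereocentre already in place) to 6-fluoro-2,3-dimethoxy-5-nitrobenzyl bromide (benzylic C4–Br and aryl C8a–F).
- Enabling feature: O1 and C3 both sit on the quaternary carbon C2, and C4 and C8a both sit on C4a of the carbocyclic six-membered ring; C8a is also ortho to C8, the future quinone carbonyl, which is carried as a nitro group that activates C8a–F and later becomes that carbonyl.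
- The β-hydroxy sulfone comes from the (S)-epoxide of a methyl ketone, itself from the Diels–Alder aldehyde of methacrolein and (E)-3-methylpenta-1,3-diene (this sets the quaternary/tertiary pair); the benzyl bromide comes from 4-fluoroveratrole.
- Ring order: cyclohexene ring (step 1), benzene ring (bought), dihydropyran ring (step 10), quinone level and the C3=C4 bond (step 12).

Key step: step 10

Remark: the commercial diene is an E/Z mixture; only the E isomer enters the cycloaddition, so it is used in excess.
Remark: the sulfonyl-bearing carbon of the chroman intermediates forms as an epimer mixture, which does not matter because that carbon becomes sp2 in the last step.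
Remark: ring descriptors refer to the cyclohexene numbered from its quaternary carbon.

**Route**

Step 1
Reactants: 1 methacrolein; 2 (E)-3-methylpenta-1,3-diene
Product: 3 (1R,2S)-1,2,3-trimethylcyclohex-3-ene-1-carbaldehyde (formyl cis to the C2 methyl)
Conditions: o-tolyl oxazaborolidine from (R)-α,α-diphenylprolinol, activated with HNTf2 (10 mol%), CH2Cl2, −78 → −40 °C (the antipodal catalyst is taken if it proves to shield the other face)
Reagents that add atoms: none
Why: Lewis-acid-catalysed Diels–Alder reaction in which the terminal methyl of the diene directs "ortho" bonding to C2 of methacrolein, the endo transition state places the formyl group cis to the new secondary methyl, and the chiral oxazaborolidinium holds the s-trans enal so that the diene meets the Si face of C2, setting the quaternary and the tertiary centre together.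

Step 2
Reactants: 3 (1R,2S)-1,2,3-trimethylcyclohex-3-ene-1-carbaldehyde
Product: 4 (E)-4-[(1S,2S)-1,2,3-trimethylcyclohex-3-en-1-yl]but-3-en-2-one
Conditions: Ph3P=CHC(O)CH3, toluene, 110 °C
Reagents that add atoms: 1-(triphenylphosphoranylidene)propan-2-one, CC(=O)C=P(c1ccccc1)(c1ccccc1)c1ccccc1
Why: Wittig olefination with a stabilised ylide on a non-enolisable neopentyl aldehyde should give the E enone without touching the ring stereocentres (the alkene geometry is lost in step 3 anyway).

Step 3
Reactants: 4 (E)-4-[(1S,2S)-1,2,3-trimethylcyclohex-3-en-1-yl]but-3-en-2-one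
Product: 5 4-[(1S,2R)-1,2,3-trimethylcyclohex-3-en-1-yl]butan-2-one
Conditions: [(Ph3P)CuH]6 (0.4 equiv), THF, H2O (5 equiv), 20 °C
Reagents that add atoms: none
Why: Conjugate reduction with the copper hydride hexamer (Stryker reduction) is selective for the enone C=C and should leave the ketone and the isolated trisubstituted ring alkene alone.

Step 4
Reactants: 5 4-[(1S,2R)-1,2,3-trimethylcyclohex-3-en-1-yl]butan-2-one
Product: 6 (2S)-2-methyl-2-{2-[(1S,2R)-1,2,3-trimethylcyclohex-3-en-1-yl]ethyl}oxirane
Conditions: Me3S(O)I, NaH, THF, 20 °C; then 5, LaLi3[(S)-1,1′-binaphthalene-2,2′-diolate]3 (5 mol%), (2,4,6-(MeO)3C6H2)3P=O (5 mol%), 5 Å MS, THF, 20 °C (catalyst enantiomer chosen for Re-face delivery)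
Reagents that add atoms: trimethylsulfoxonium iodide, C[S+](C)(C)=O.[I-]
Why: Catalytic asymmetric Corey–Chaykovsky epoxidation of a methyl ketone, in which the La/Li binaphthoxide catalyst tells methyl from the primary alkyl chain and delivers CH2 to the Re face, setting the (S)-configured quaternary C–O carbon by catalyst control.

Step 5
Reactants: 6 (2S)-2-methyl-2-{2-[(1S,2R)-1,2,3-trimethylcyclohex-3-en-1-yl]ethyl}oxirane
Product: 7 (2S)-2-methyl-1-(phenylsulfonyl)-4-[(1S,2R)-1,2,3-trimethylcyclohex-3-en-1-yl]butan-2-ol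
Conditions: PhSO2Na (2 equiv), AcOH (1.1 equiv), DMF/H2O (4:1), 90 °C
Reagents that add atoms: sodium benzenesulfinate, [Na+].[O-]S(=O)c1ccccc1
Why: SN2 opening of the 2,2-disubstituted epoxide by the sulfur of the sulfinate occurs at the unhindered CH2 terminus, so the C–O bond of the stereocentre is untouched and its configuration is retained.

Step 6
Reactants: 8 4-fluoro-1,2-dimethoxybenzene
Product: 9 6-fluoro-2,3-dimethoxybenzaldehyde
Conditions: n-BuLi, THF, −78 °C; DMF; aq. HCl
Reagents that add atoms: N,N-dimethylformamide, CN(C)C=O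
Why: Directed ortho-lithiation takes place at the C–H flanked by fluorine and methoxy (the most acidic position), and the aryllithium is formylated by DMF.

Step 7
Reactants: 9 6-fluoro-2,3-dimethoxybenzaldehyde
Product: 10 6-fluoro-2,3-dimethoxy-5-nitrobenzaldehyde
Conditions: HNO3 (70%), AcOH, 10 °C
Reagents that add atoms: nitric acid, O[N+](=O)[O-]
Why: Electrophilic aromatic nitration should go to the one free position that is para to a methoxy group, ortho to fluorine and meta to the formyl group, the other free position being para to the deactivating formyl group.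

Step 8
Reactants: 10 6-fluoro-2,3-dimethoxy-5-nitrobenzaldehyde
Product: 11 (6-fluoro-2,3-dimethoxy-5-nitrophenyl)methanol
Conditions: BH3·THF, THF, 0 °C; MeOH/H2O quench
Reagents that add atoms: none
Why: Borane reduces the aldehyde chemoselectively in the presence of the nitro group and offers no alkoxide nucleophile for the labile fluoride that sits between the formyl and nitro groups.

Step 9
Reactants: 11 (6-fluoro-2,3-dimethoxy-5-nitrophenyl)methanol
Product: 12 6-fluoro-2,3-dimethoxy-5-nitrobenzyl bromide
Conditions: PBr3, CH2Cl2, 0 °C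
Reagents that add atoms: phosphorus tribromide, BrP(Br)Br
Why: Standard conversion of a benzylic alcohol into the bromide by SN2 displacement on its phosphite ester.

Step 10
Reactants: 7 (2S)-2-methyl-1-(phenylsulfonyl)-4-[(1S,2R)-1,2,3-trimethylcyclohex-3-en-1-yl]butan-2-ol; 12 6-fluoro-2,3-dimethoxy-5-nitrobenzyl bromide
Product: 14 (2S)-5,6-dimethoxy-2-methyl-8-nitro-3-(phenylsulfonyl)-2-{2-[(1S,2R)-1,2,3-trimethylcyclohex-3-en-1-yl]ethyl}chromane (C3 epimers), via lithium alkoxide of the C-benzylated hydroxy sulfone 13 (not isolated)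
Conditions: 7, LiN(i-Pr)2 (2.1 equiv), THF, −78 °C; then 12, DMPU, −78 → 20 °C
Reagents that add atoms: none
Why: LiN(i-Pr)2 should give the O,C-dilithio derivative of 7, whose α-sulfonyl carbanion (C3) displaces the benzylic bromide of 12 (C3–C4 bond), after which the tertiary lithium alkoxide adds to the fluorine-bearing carbon C8a ortho to the nitro group and expels fluoride through a Meisenheimer complex (O1–C8a bond). The closest known reaction types are the C-alkylation of β-hydroxy sulfone dianions and the intramolecular SNAr etherification of ortho-fluoronitroarenes. The dihydropyran ring closes in a 6-exo-trig SNAr mode, one fragment supplying O1–C2–C3 and the other C4–C4a–C8a. C2 is carried unchanged from the epoxide-derived carbinol because no bond at C2 is touched, whereas C3 forms without control and is erased when the sulfinate leaves in step 12. The step needs C- before O-alkylation (the carbanion is by far the better nucleophile for the benzylic bromide), attack at CH2Br and not at the C–F carbon at −78 °C (the fluoride is flanked by two ortho substituents and is reached only by the tethered alkoxide on warming), and ring closure faster than retro-addition of the β-oxido sulfone (secured by the nitro activation and the six-membered transition state).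

Step 11
Reactants: 14 (2S)-5,6-dimethoxy-2-methyl-8-nitro-3-(phenylsulfonyl)-2-{2-[(1S,2R)-1,2,3-trimethylcyclohex-3-en-1-yl]ethyl}chromane
Product: 15 (2S)-5,6-dimethoxy-2-methyl-3-(phenylsulfonyl)-2-{2-[(1S,2R)-1,2,3-trimethylcyclohex-3-en-1-yl]ethyl}chroman-8-amine
Conditions: Fe powder, NH4Cl, EtOH/H2O (4:1), 70 °C
Reagents that add atoms: none
Why: Béchamp-type reduction with iron and NH4Cl should reduce the nitro group to the aniline without touching the sulfone, the aryl ether or the trisubstituted alkene.

Step 12
Reactants: 15 (2S)-5,6-dimethoxy-2-methyl-3-(phenylsulfonyl)-2-{2-[(1S,2R)-1,2,3-trimethylcyclohex-3-en-1-yl]ethyl}chroman-8-amine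
Product: 17 (2S)-6-methoxy-2-methyl-2-{2-[(1S,2R)-1,2,3-trimethylcyclohex-3-en-1-yl]ethyl}-2H-chromene-5,8-dione (target), via quinone sulfone 16 (not isolated)
Conditions: (NH4)2Ce(NO3)6 (2.5 equiv), MeCN/H2O (2:1), 0 °C; extraction; then Et3N (2 equiv), CH2Cl2, 0 → 20 °C
Reagents that add atoms: water, O
Why: Oxidation of the para-methoxyaniline by (NH4)2Ce(NO3)6 should give the quinone monoimine, which is hydrolysed in the aqueous acid to the para-quinone 16 with loss of methanol, and Et3N then removes a C4 proton (vinylogous to the C8 carbonyl through C4a=C8a) so that benzenesulfinate leaves from C3 (E1cB), the ring enforcing the cis C3=C4 bond.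

**Compound list**

1 | methacrolein (2-methylprop-2-enal) | CC(=C)C=O | starting material
2 | (E)-3-methylpenta-1,3-diene | C=C/C(C)=C/C | starting material
3 | (1R,2S)-1,2,3-trimethylcyclohex-3-ene-1-carbaldehyde | O=C[C@]1(C)CCC=C(C)[C@@H]1C | intermediate
4 | (E)-4-[(1S,2S)-1,2,3-trimethylcyclohex-3-en-1-yl]but-3-en-2-one | CC(=O)/C=C/[C@]1(C)CCC=C(C)[C@@H]1C | intermediate
5 | 4-[(1S,2R)-1,2,3-trimethylcyclohex-3-en-1-yl]butan-2-one | CC(=O)CC[C@]1(C)CCC=C(C)[C@@H]1C | intermediate
6 | (2S)-2-methyl-2-{2-[(1S,2R)-1,2,3-trimethylcyclohex-3-en-1-yl]ethyl}oxirane | C1[C@](C)(CC[C@]2(C)CCC=C(C)[C@@H]2C)O1 | intermediate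
7 | (2S)-2-methyl-1-(phenylsulfonyl)-4-[(1S,2R)-1,2,3-trimethylcyclohex-3-en-1-yl]butan-2-ol | O=S(=O)(c1ccccc1)C[C@](C)(CC[C@]2(C)CCC=C(C)[C@@H]2C)O | intermediate
8 | 4-fluoro-1,2-dimethoxybenzene | COc1ccc(F)cc1OC | starting material
9 | 6-fluoro-2,3-dimethoxybenzaldehyde | O=Cc1c(F)ccc(OC)c1OC | intermediate
10 | 6-fluoro-2,3-dimethoxy-5-nitrobenzaldehyde | O=Cc1c(F)c([N+](=O)[O-])cc(OC)c1OC | intermediate
11 | (6-fluoro-2,3-dimethoxy-5-nitrophenyl)methanol | OCc1c(F)c([N+](=O)[O-])cc(OC)c1OC | intermediate
12 | 6-fluoro-2,3-dimethoxy-5-nitrobenzyl bromide | BrCc1c(F)c([N+](=O)[O-])cc(OC)c1OC | intermediate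
13 | (3S)-1-(6-fluoro-2,3-dimethoxy-5-nitrophenyl)-3-methyl-2-(phenylsulfonyl)-5-[(1S,2R)-1,2,3-trimethylcyclohex-3-en-1-yl]pentan-3-ol (C2 epimers; lithium alkoxide in the flask, drawn as the alcohol; not isolated) | O=S(=O)(c1ccccc1)C(Cc2c(F)c([N+](=O)[O-])cc(OC)c2OC)[C@](C)(CC[C@]3(C)CCC=C(C)[C@@H]3C)O | intermediate
14 | (2S)-5,6-dimethoxy-2-methyl-8-nitro-3-(phenylsulfonyl)-2-{2-[(1S,2R)-1,2,3-trimethylcyclohex-3-en-1-yl]ethyl}chromane (C3 epimers) | C1(S(=O)(=O)c2ccccc2)[C@](C)(CC[C@]3(C)CCC=C(C)[C@@H]3C)Oc4c(C1)c(OC)c(OC)cc4[N+](=O)[O-] | intermediate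
15 | (2S)-5,6-dimethoxy-2-methyl-3-(phenylsulfonyl)-2-{2-[(1S,2R)-1,2,3-trimethylcyclohex-3-en-1-yl]ethyl}chroman-8-amine (C3 epimers) | C1(S(=O)(=O)c2ccccc2)[C@](C)(CC[C@]3(C)CCC=C(C)[C@@H]3C)Oc4c(C1)c(OC)c(OC)cc4N | intermediate
16 | (2S)-6-methoxy-2-methyl-3-(phenylsulfonyl)-2-{2-[(1S,2R)-1,2,3-trimethylcyclohex-3-en-1-yl]ethyl}-3,4-dihydro-2H-chromene-5,8-dione (C3 epimers; not isolated) | COC1=CC(=O)C2=C(CC(S(=O)(=O)c3ccccc3)[C@](C)(CC[C@]4(C)CCC=C(C)[C@@H]4C)O2)C1=O | intermediate
17 | (2S)-6-methoxy-2-methyl-2-{2-[(1S,2R)-1,2,3-trimethylcyclohex-3-en-1-yl]ethyl}-2H-chromene-5,8-dione | COC1=CC(=O)C2=C(C=C[C@](C)(CC[C@]3(C)CCC=C(C)[C@@H]3C)O2)C1=O | target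

**Step count and risks**

Total step count: 12. Longest linear sequence: 8 steps (steps 1–5, then 10–12).

Steps most likely to fail:

1. Step 10. What may go wrong: electron transfer from, or addition of, the dilithio sulfone to the nitroarene; attack of the carbanion at the fluorine-bearing carbon; or retro-addition of the β-oxido sulfone before ring closure, which would also erode C2. Fallback, setting out from 7 and coming back at 16: the dianion of 7 (LiN(i-Pr)2, THF, −78 °C) is alkylated with 3-(bromomethyl)-1,2,4,5-tetramethoxybenzene F1, itself made from commercial 1,2,4,5-tetramethoxybenzene with paraformaldehyde and HBr in AcOH. This should give the tetramethoxyaryl hydroxy sulfone F2. Oxidation with (NH4)2Ce(NO3)6 in MeCN/H2O should give the 2,5-dimethoxy-1,4-benzoquinone F3 (either pair of para methoxy groups leads to the same quinone). Catalytic TsOH in benzene should then make the tertiary hydroxyl displace the methoxy group next to the side chain by addition–elimination on the vinylogous ester, giving 16, which continues with the Et3N treatment of step 12.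

2. Step 1. What may go wrong: poor endo or facial selectivity, or "meta" bonding of the diene, in a cycloaddition that must fix two adjacent centres at once. Fallback, setting out from 2 and coming back at 3: auxiliary-controlled Diels–Alder reaction of 2 with (S)-3-acryloyl-4-benzyloxazolidin-2-one F4 (from (S)-4-benzyloxazolidin-2-one and acryloyl chloride) under Et2AlCl in CH2Cl2 at −78 °C should give the endo imide F5 with the secondary methyl centre set by the auxiliary. MeOMgBr in MeOH should give the methyl ester F6. Deprotonation with LiN(i-Pr)2 and methylation with MeI, anti to the neighbouring ring methyl, should give the quaternary ester F7. Reduction with i-Bu2AlH in CH2Cl2 at −78 °C should give 3.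

3. Step 12. What may go wrong: over-oxidation of the electron-rich aminochroman (ring opening at the aryl ether, attack on the ring alkene) or incomplete hydrolysis of the quinone imine. Fallback, setting out from 15 and coming back at 16: diazotisation (NaNO2, H2SO4, 0 °C) and copper-mediated hydroxy-dediazoniation (Cu2O, Cu(NO3)2, H2O) should give the 8-hydroxychroman F8. Oxidative demethylation of this para-methoxyphenol with PhI(OAc)2 in MeCN/H2O should give 16, which continues with the Et3N treatment of step 12.

Further compounds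
F1 | step 10 | 3-(bromomethyl)-1,2,4,5-tetramethoxybenzene | BrCc1c(OC)c(OC)cc(OC)c1OC
F2 | step 10 | (3S)-3-methyl-2-(phenylsulfonyl)-1-(2,3,5,6-tetramethoxyphenyl)-5-[(1S,2R)-1,2,3-trimethylcyclohex-3-en-1-yl]pentan-3-ol | O=S(=O)(c1ccccc1)C(Cc2c(OC)c(OC)cc(OC)c2OC)[C@](C)(CC[C@]3(C)CCC=C(C)[C@@H]3C)O
F3 | step 10 | 3-{(3S)-3-hydroxy-3-methyl-2-(phenylsulfonyl)-5-[(1S,2R)-1,2,3-trimethylcyclohex-3-en-1-yl]pentyl}-2,5-dimethoxy-1,4-benzoquinone | COC1=CC(=O)C(OC)=C(CC(S(=O)(=O)c2ccccc2)[C@](C)(CC[C@]3(C)CCC=C(C)[C@@H]3C)O)C1=O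
F4 | step 1 | (S)-3-acryloyl-4-benzyloxazolidin-2-one | C=CC(=O)N1[C@@H](Cc2ccccc2)COC1=O
F5 | step 1 | (S)-4-benzyl-3-[(1R,2R)-2,3-dimethylcyclohex-3-ene-1-carbonyl]oxazolidin-2-one | O=C([C@@H]1CCC=C(C)[C@@H]1C)N1[C@@H](Cc2ccccc2)COC1=O
F6 | step 1 | methyl (1R,2R)-2,3-dimethylcyclohex-3-ene-1-carboxylate | COC(=O)[C@@H]1CCC=C(C)[C@@H]1C
F7 | step 1 | methyl (1R,2S)-1,2,3-trimethylcyclohex-3-ene-1-carboxylate | COC(=O)[C@]1(C)CCC=C(C)[C@@H]1C
F8 | step 12 | (2S)-5,6-dimethoxy-2-methyl-3-(phenylsulfonyl)-2-{2-[(1S,2R)-1,2,3-trimethylcyclohex-3-en-1-yl]ethyl}chroman-8-ol | C1(S(=O)(=O)c2ccccc2)[C@](C)(CC[C@]3(C)CCC=C(C)[C@@H]3C)Oc4c(C1)c(OC)c(OC)cc4O
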